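**Strategy.** The route rests on cutting the C7–C8 bond of the cyclobutane (bicyclo[4.2.0]octane numbering: C1 fusion CH, C6 fusion C–Me, C7 CH–Me, C8 bearing methyl and pyranone C6′) and re-inserting C6′ into the ring, which leads back to a cis-hydrindan-2-one. Since C8 carries an exocyclic carbon between C1 and C7, it is the carbene carbon of an α-diazoketone: one photochemical Wolff rearrangement shifts C7 onto C8, contracts the cyclopentanone to the cyclobutane and delivers C6′ as a methanol-trapped ketene. The precursor is the cis-fused 1-diazo-3,3a,5,7-tetramethylhydrindan-2-one, its diene masked as a C6 dimethyl ketal.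

Key step: step 8

Remark: the 2,4-diene is carried through the contraction as an ene-ketal (hydrindane C6 dimethyl ketal, C4=C5, sp3 C7) and released in steps 10–12; skeleton, ring closed and bond formed are unchanged, C7a–H is then not allylic to the carbene carbon, and C3 stays conformationally locked until it can no longer enolise.
Locants: hydrindane numbering through step 7, bicyclo[4.2.0]octane numbering from step 8 (hydrindane C1, C3, C3a, C7a, C7, C6, C5, C4 become C8, C7, C6, C1, C2, C3, C4, C5).

Step 1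
Reactants: 1 4-methoxy-3-methylphenol
Product: 2 4,4-dimethoxy-3-methylcyclohexa-2,5-dien-1-one
Conditions: PhI(OAc)2, MeOH, 0 °C
Reagents that add atoms: methanol, CO
Why: Oxidative dearomatisation of a 4-methoxyphenol by PhI(OAc)2, in which methanol adds at the methoxy-bearing para carbon to give the quinone monoketal; no stereocentre is formed.

Step 2
Reactants: 2 4,4-dimethoxy-3-methylcyclohexa-2,5-dien-1-one; 3 prop-2-en-1-yl acetate (allyl acetate)
Product: 5 (5R,6R)-4,4-dimethoxy-3,5-dimethyl-6-(prop-2-en-1-yl)cyclohex-2-en-1-one (5-methyl and 6-allyl trans), via zinc enolate 4 (not isolated)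
Conditions: Me2Zn, Cu(OTf)2 (2 mol%), BINOL-derived bis(1-phenylethyl)amine phosphoramidite (4 mol%), toluene, −25 °C; then 3, Pd(PPh3)4 (3 mol%), 0 °C
Reagents that add atoms: dimethylzinc, C[Zn]C
Why: Copper-catalysed enantioselective conjugate addition of Me2Zn reaches only the unsubstituted enone arm (the β-methylated arm is inert), the ligand antipode being chosen so that C5 becomes R, and zinc enolate 4 is then allylated through a π-allylpalladium intermediate (Tsuji–Trost) anti to the new C5 methyl, which should give the trans-5,6 product.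

Step 3
Reactants: 5 (5R,6R)-4,4-dimethoxy-3,5-dimethyl-6-(prop-2-en-1-yl)cyclohex-2-en-1-one
Product: 6 (5R,6R)-4,4-dimethoxy-3,5-dimethyl-6-(2-oxopropyl)cyclohex-2-en-1-one
Conditions: PdCl2 (10 mol%), CuCl, O2 (1 atm), DMF/H2O 7:1, rt
Reagents that add atoms: water, O
Why: Tsuji–Wacker oxidation, in which Markovnikov hydroxypalladation of the monosubstituted alkene gives the methyl ketone while the trisubstituted enone alkene and the cross-conjugated, acid-resistant ketal are left alone; no stereocentre changes.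

Step 4
Reactants: 6 (5R,6R)-4,4-dimethoxy-3,5-dimethyl-6-(2-oxopropyl)cyclohex-2-en-1-one
Product: 7 (7R,7aR)-6,6-dimethoxy-5,7-dimethyl-1,6,7,7a-tetrahydro-2H-inden-2-one
Conditions: KOH, MeOH, 0 °C to rt
Reagents that add atoms: none
Why: Intramolecular aldol condensation of the 1,4-diketone, in which the methyl-ketone enolate can reach only the ring carbonyl in a five-membered closure and E1cB loss of water gives the linear dienone; the enolisable C7a stays trans to the configurationally fixed C7 methyl, its thermodynamic arrangement.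

Step 5
Reactants: 7 (7R,7aR)-6,6-dimethoxy-5,7-dimethyl-1,6,7,7a-tetrahydro-2H-inden-2-one
Product: 9 (3R,3aR,7R,7aR)-6,6-dimethoxy-3,3a,5,7-tetramethyl-1,3,3a,6,7,7a-hexahydro-2H-inden-2-one (cis-fused; 3-Me, 3a-Me and H-7a on one face; 7-Me trans to C1), via lithium enolate 8 (not isolated)
Conditions: Me2CuLi (from CuI, 2 MeLi), Et2O, −40 to 0 °C; then MeI, HMPA, THF, −20 °C to rt; buffered work-up
Reagents that add atoms: lithium dimethylcuprate, [Li+].C[Cu-]C; iodomethane, CI
Why: Cuprate conjugate addition followed by enolate alkylation: the distal terminus C5 is fully substituted and neopentylic, so methyl should add 1,4 at C3a on the face of H-7a (the other face carries ring carbon C7), giving the cis fusion, and the regiospecific enolate 8, whose C3 sits pseudoaxially under the six-membered ring (locked by the equatorial trans 7-methyl), should take methyl iodide on the open convex face, syn to the 3a-methyl.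

Step 6
Reactants: 9 (3R,3aR,7R,7aR)-6,6-dimethoxy-3,3a,5,7-tetramethyl-1,3,3a,6,7,7a-hexahydro-2H-inden-2-one
Product: 11 1-(trifluoroacetyl) derivative of 9, drawn as its C1=C2 enol, via lithium enolate 10 (not isolated)
Conditions: LiN(SiMe3)2, THF, −78 °C; CF3CO2CH2CF3, −78 °C; AcOH quench
Reagents that add atoms: 2,2,2-trifluoroethyl trifluoroacetate, O=C(OCC(F)(F)F)C(F)(F)F
Why: Kinetic deprotonation at −78 °C takes the only α-methylene (C1) and not the methine C3 beside the quaternary centre, and enolate 10 is acylated by the trifluoroacetate (crossed Claisen activation for diazo transfer); C3 is not epimerised under these conditions.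

Step 7
Reactants: 11 1-(trifluoroacetyl) derivative of 9
Product: 12 (3R,3aS,7R,7aR)-1-diazo-6,6-dimethoxy-3,3a,5,7-tetramethyl-1,3,3a,6,7,7a-hexahydro-2H-inden-2-one
Conditions: MsN3, Et3N, H2O (1 equiv), MeCN, rt
Reagents that add atoms: methanesulfonyl azide, CS(=O)(=O)N=[N+]=[N-]
Why: Detrifluoroacetylative diazo transfer, in which the enolate of 11 adds to the terminal nitrogen of the sulfonyl azide and the adduct fragments to the diazoketone and the N-sulfonyl trifluoroacetamide, placing the diazo group at C1 only; no stereocentre is touched.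

Step 8
Reactants: 12 (3R,3aS,7R,7aR)-1-diazo-6,6-dimethoxy-3,3a,5,7-tetramethyl-1,3,3a,6,7,7a-hexahydro-2H-inden-2-one
Product: 14 methyl (1S,2R,6R,7S,8S)-3,3-dimethoxy-2,4,6,7-tetramethylbicyclo[4.2.0]oct-4-ene-8-carboxylate, via ketene 13 (not isolated)
Conditions: hν (365 nm), degassed MeOH, 5 °C
Reagents that add atoms: methanol, CO
Why: Direct excitation of the s-Z-locked cyclic α-diazoketone expels N2 and the C2–C3 ring bond migrates to the diazo carbon (hydrindane C3 to C1, that is C7 to C8), in concert or through the singlet ketocarbene, so that the former carbonyl carbon leaves the ring as ketene 13, to which methanol adds. This is the photochemical Wolff rearrangement in its ring-contracting form, as known for 2-diazocyclopentanones giving cyclobutanecarboxylates. The four-membered ring is closed by this 1,2-alkyl shift, a contraction of the five-membered ring inside the existing cis-fused bicycle and not an end-to-end cyclisation. The migrating carbon keeps its configuration and C1 and C6 are not involved, so the cis fusion and the syn 6,7-dimethyl pattern pass unchanged from 12; the new C8 centre is set only by convex-face protonation of the ester enol (one epimer is drawn) and is erased in step 9. The selectivity needed is alkyl shift over O–H insertion into methanol and over 1,2-hydrogen shift from C7a, and it should be favoured by the enforced s-Z geometry, unsensitised irradiation at the weak long-wavelength band and the non-allylic C7a–H of the ene-ketal precursor. Regiochemistry is not in question, because the diazo group sits on the only methylene and C3 is the only carbon that can migrate.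

Step 9
Reactants: 14 methyl (1S,2R,6R,7S,8S)-3,3-dimethoxy-2,4,6,7-tetramethylbicyclo[4.2.0]oct-4-ene-8-carboxylate
Product: 16 methyl (1R,2R,6R,7R,8S)-3,3-dimethoxy-2,4,6,7,8-pentamethylbicyclo[4.2.0]oct-4-ene-8-carboxylate (6-, 7- and 8-methyl on the convex face, CO2Me on the concave face), via lithium enolate 15 (not isolated)
Conditions: LiN(i-Pr)2, THF, −78 °C; MeI, DMPU, −78 to −20 °C
Reagents that add atoms: iodomethane, CI
Why: Ester enolate alkylation, in which the exocyclic enolate 15 should take methyl iodide on the convex face of the cis-fused bicycle (the concave face is covered by the six-membered ring and its equatorial C2 methyl), so that the new methyl is exo and the carboxyl carbon endo.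

Step 10
Reactants: 16 methyl (1R,2R,6R,7R,8S)-3,3-dimethoxy-2,4,6,7,8-pentamethylbicyclo[4.2.0]oct-4-ene-8-carboxylate
Product: 17 methyl 2,4,6,7,8-pentamethyl-3-oxobicyclo[4.2.0]oct-4-ene-8-carboxylate (C1, C6, C7, C8 as in 16)
Conditions: PPTS (cat.), acetone/H2O 10:1, rt
Reagents that add atoms: water, O
Why: Acid-catalysed hydrolysis of the allylic dimethyl ketal through its alkene-stabilised oxocarbenium ion, run with a weak acid so that the enone next to the cyclobutane is not protonated; C2 becomes epimerisable, which is irrelevant because it is planarised in step 11.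

Step 11
Reactants: 17 methyl 2,4,6,7,8-pentamethyl-3-oxobicyclo[4.2.0]oct-4-ene-8-carboxylate
Product: 19 methyl 2,4,6,7,8-pentamethyl-3-(trifluoromethanesulfonyloxy)bicyclo[4.2.0]octa-2,4-diene-8-carboxylate (C1, C6, C7, C8 as in 16), via potassium dienolate 18 (not isolated)
Conditions: KN(SiMe3)2, THF, −78 °C; PhNTf2, −78 to 0 °C; H2O
Reagents that add atoms: N-phenylbis(trifluoromethanesulfonimide), O=S(=O)(N(c1ccccc1)S(=O)(=O)C(F)(F)F)C(F)(F)F
Why: Enol triflate formation: the enone has a single enolisable position (the α′ hydrogen at C2; C6 is quaternary and the ester has no α-hydrogen), so the cross-conjugated dienolate 18 forms regiospecifically and is O-sulfonylated by the triflimide.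

Step 12
Reactants: 19 methyl 2,4,6,7,8-pentamethyl-3-(trifluoromethanesulfonyloxy)bicyclo[4.2.0]octa-2,4-diene-8-carboxylate
Product: 20 methyl (1R,6R,7R,8S)-2,4,6,7,8-pentamethylbicyclo[4.2.0]octa-2,4-diene-8-carboxylate
Conditions: Pd(OAc)2 (5 mol%), PPh3 (10 mol%), HCO2H, Bu3N, DMF, 40 °C
Reagents that add atoms: none
Why: Palladium-catalysed formate reduction of an enol triflate: zerovalent palladium inserts into the C–OTf bond, formate gives a palladium hydride by loss of CO2 and reductive elimination forms C3–H, releasing the 2,4-diene without a cationic intermediate next to the cyclobutane.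

Step 13
Reactants: 20 methyl (1R,6R,7R,8S)-2,4,6,7,8-pentamethylbicyclo[4.2.0]octa-2,4-diene-8-carboxylate
Product: 21 (1R,6R,7R,8S)-2,4,6,7,8-pentamethylbicyclo[4.2.0]octa-2,4-diene-8-carbaldehyde
Conditions: i-Bu2AlH, CH2Cl2, −78 °C; aq. potassium sodium tartrate
Reagents that add atoms: none
Why: Partial reduction of the ester with i-Bu2AlH, whose tetrahedral aluminium hemiacetal should survive at −78 °C for this neopentyl-type ester and collapse to the aldehyde only on work-up; no stereocentre is affected.

Step 14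
Reactants: 21 (1R,6R,7R,8S)-2,4,6,7,8-pentamethylbicyclo[4.2.0]octa-2,4-diene-8-carbaldehyde; 22 methyl 2-methyl-3-oxopentanoate
Product: 24 methyl 5-hydroxy-2,4-dimethyl-3-oxo-5-(2,4,6,7,8-pentamethylbicyclo[4.2.0]octa-2,4-dien-8-yl)pentanoate (ring as in 21; side-chain diastereomers), via dianion 23 (not isolated)
Conditions: 22, NaH, THF, 0 °C; n-BuLi, 0 °C; then 21, −78 to −20 °C; H2O
Reagents that add atoms: none
Why: Aldol addition of a β-keto ester dianion, whose more reactive γ-carbanion adds to the aldehyde; the three new stereocentres form unselectively and are removed in steps 15 and 16.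

Step 15
Reactants: 24 methyl 5-hydroxy-2,4-dimethyl-3-oxo-5-(2,4,6,7,8-pentamethylbicyclo[4.2.0]octa-2,4-dien-8-yl)pentanoate
Product: 25 methyl 2,4-dimethyl-3,5-dioxo-5-(2,4,6,7,8-pentamethylbicyclo[4.2.0]octa-2,4-dien-8-yl)pentanoate (ring as in 21)
Conditions: Dess–Martin periodinane, NaHCO3, CH2Cl2, rt
Reagents that add atoms: none
Why: Dess–Martin oxidation of the secondary alcohol to the ketone under buffered, neutral conditions that leave the diene and the β-dicarbonyl system intact.

Step 16
Reactants: 25 methyl 2,4-dimethyl-3,5-dioxo-5-(2,4,6,7,8-pentamethylbicyclo[4.2.0]octa-2,4-dien-8-yl)pentanoate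
Product: 26 4-hydroxy-3,5-dimethyl-6-[(1R,6R,7R,8S)-2,4,6,7,8-pentamethylbicyclo[4.2.0]octa-2,4-dien-8-yl]-2H-pyran-2-one
Conditions: DBU, toluene, rt to 40 °C
Reagents that add atoms: none
Why: Base-mediated lactonisation of the β,δ-diketo ester, in which the enolate oxygen of the δ-ketone attacks the ester carbonyl (six-membered ring, loss of methanol) and tautomerisation gives the 4-hydroxy-2-pyranone; the temperature is held at or below 40 °C to keep the bicyclooctadiene from thermal 6π ring opening.

Step 17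
Reactants: 26 4-hydroxy-3,5-dimethyl-6-[(1R,6R,7R,8S)-2,4,6,7,8-pentamethylbicyclo[4.2.0]octa-2,4-dien-8-yl]-2H-pyran-2-one
Product: 27 2-methoxy-3,5-dimethyl-6-[(1R,6R,7R,8S)-2,4,6,7,8-pentamethylbicyclo[4.2.0]octa-2,4-dien-8-yl]-4H-pyran-4-one
Conditions: MeOTf, 2,6-di-tert-butylpyridine, CH2Cl2, 0 °C to rt
Reagents that add atoms: methyl trifluoromethanesulfonate, COS(=O)(=O)C(F)(F)F
Why: O-Methylation with a hard methylating agent, which alkylates the neutral hydroxypyranone at the lactone carbonyl oxygen so that loss of the 4-OH proton gives the 2-methoxy-4-pyranone rather than the 4-methoxy-2-pyranone; the hindered pyridine only buffers the triflic acid and so protects the diene.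

Step 18
Reactants: 27 2-methoxy-3,5-dimethyl-6-[(1R,6R,7R,8S)-2,4,6,7,8-pentamethylbicyclo[4.2.0]octa-2,4-dien-8-yl]-4H-pyran-4-one
Product: 28 CNP0183511.1, 2-methoxy-3,5-dimethyl-6-(1,3,4,5,10-pentamethyl-7,8-dioxatricyclo[4.2.2.0(2,5)]dec-9-en-3-yl)-4H-pyran-4-one (peroxide bridge anti to the cyclobutane)
Conditions: O2, methylene blue (cat.), visible light, CH2Cl2, 0 °C
Reagents that add atoms: oxygen, O=O
Why: [4+2] Cycloaddition of singlet oxygen to the cisoid 2,4-diene across C2 and C5, the oxygen approaching the convex face, anti to the cyclobutane and its endo pyranone, which should set both new C–O stereocentres as in the target.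

**Compound list**

1 | 4-methoxy-3-methylphenol | COc1ccc(O)cc1C | starting material
2 | 4,4-dimethoxy-3-methylcyclohexa-2,5-dien-1-one | O=C1C=CC(OC)(OC)C(C)=C1 | intermediate
3 | prop-2-en-1-yl acetate | CC(=O)OCC=C | starting material
4 | methylzinc dienolate of (5R)-4,4-dimethoxy-3,5-dimethylcyclohex-2-en-1-one (O–Zn at C1, C1=C6) | C[Zn]OC1=C[C@@H](C)C(OC)(OC)C(C)=C1 | intermediate (not isolated)
5 | (5R,6R)-4,4-dimethoxy-3,5-dimethyl-6-(prop-2-en-1-yl)cyclohex-2-en-1-one | O=C1C=C(C)C(OC)(OC)[C@H](C)[C@H]1CC=C | intermediate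
6 | (5R,6R)-4,4-dimethoxy-3,5-dimethyl-6-(2-oxopropyl)cyclohex-2-en-1-one | O=C1C=C(C)C(OC)(OC)[C@H](C)[C@H]1CC(C)=O | intermediate
7 | (7R,7aR)-6,6-dimethoxy-5,7-dimethyl-1,6,7,7a-tetrahydro-2H-inden-2-one | C1C(=O)C=C2C=C(C)C(OC)(OC)[C@H](C)[C@@H]12 | intermediate
8 | lithium enolate (C2–OLi, C2=C3) of the cis-fused 3a-methylated ketone | C1C(O[Li])=C[C@@]2(C)C=C(C)C(OC)(OC)[C@H](C)[C@@H]12 | intermediate (not isolated)
9 | (3R,3aR,7R,7aR)-6,6-dimethoxy-3,3a,5,7-tetramethyl-1,3,3a,6,7,7a-hexahydro-2H-inden-2-one | C1C(=O)[C@H](C)[C@@]2(C)C=C(C)C(OC)(OC)[C@H](C)[C@@H]12 | intermediate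
10 | lithium enolate of 9 (C1=C2) | C1=C(O[Li])[C@H](C)[C@@]2(C)C=C(C)C(OC)(OC)[C@H](C)[C@@H]12 | intermediate (not isolated)
11 | 1-(trifluoroacetyl) derivative of 9, C1=C2 enol form | FC(F)(F)C(=O)C1=C(O)[C@H](C)[C@@]2(C)C=C(C)C(OC)(OC)[C@H](C)[C@@H]12 | intermediate
12 | (3R,3aS,7R,7aR)-1-diazo-6,6-dimethoxy-3,3a,5,7-tetramethyl-1,3,3a,6,7,7a-hexahydro-2H-inden-2-one | [N-]=[N+]=C1C(=O)[C@H](C)[C@@]2(C)C=C(C)C(OC)(OC)[C@H](C)[C@@H]12 | intermediate
13 | 3,3-dimethoxy-2,4,6,7-tetramethyl-8-(oxomethylidene)bicyclo[4.2.0]oct-4-ene (ketene; ring centres as in 14) | O=C=C1[C@H](C)[C@@]2(C)C=C(C)C(OC)(OC)[C@H](C)[C@@H]12 | intermediate (not isolated)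
14 | methyl (1S,2R,6R,7S,8S)-3,3-dimethoxy-2,4,6,7-tetramethylbicyclo[4.2.0]oct-4-ene-8-carboxylate | COC(=O)[C@H]1[C@H](C)[C@@]2(C)C=C(C)C(OC)(OC)[C@H](C)[C@@H]12 | intermediate
15 | lithium ester enolate of 14 | COC(O[Li])=C1[C@H](C)[C@@]2(C)C=C(C)C(OC)(OC)[C@H](C)[C@@H]12 | intermediate (not isolated)
16 | methyl (1R,2R,6R,7R,8S)-3,3-dimethoxy-2,4,6,7,8-pentamethylbicyclo[4.2.0]oct-4-ene-8-carboxylate | COC(=O)[C@@]1(C)[C@H](C)[C@@]2(C)C=C(C)C(OC)(OC)[C@H](C)[C@@H]12 | intermediate
17 | methyl 2,4,6,7,8-pentamethyl-3-oxobicyclo[4.2.0]oct-4-ene-8-carboxylate (C1, C6, C7, C8 as in 16) | COC(=O)[C@@]1(C)[C@H](C)[C@@]2(C)C=C(C)C(=O)[C@H](C)[C@@H]12 | intermediate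
18 | potassium dienolate of 17 (C2=C3–OK) | COC(=O)[C@@]1(C)[C@H](C)[C@@]2(C)C=C(C)C(O[K])=C(C)[C@@H]12 | intermediate (not isolated)
19 | methyl 2,4,6,7,8-pentamethyl-3-(trifluoromethanesulfonyloxy)bicyclo[4.2.0]octa-2,4-diene-8-carboxylate (C1, C6, C7, C8 as in 16) | COC(=O)[C@@]1(C)[C@H](C)[C@@]2(C)C=C(C)C(OS(=O)(=O)C(F)(F)F)=C(C)[C@@H]12 | intermediate
20 | methyl (1R,6R,7R,8S)-2,4,6,7,8-pentamethylbicyclo[4.2.0]octa-2,4-diene-8-carboxylate | COC(=O)[C@@]1(C)[C@H](C)[C@@]2(C)C=C(C)C=C(C)[C@@H]12 | intermediate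
21 | (1R,6R,7R,8S)-2,4,6,7,8-pentamethylbicyclo[4.2.0]octa-2,4-diene-8-carbaldehyde | O=C[C@@]1(C)[C@H](C)[C@@]2(C)C=C(C)C=C(C)[C@@H]12 | intermediate
22 | methyl 2-methyl-3-oxopentanoate (racemic) | CCC(=O)C(C)C(=O)OC | starting material
23 | sodium lithium dianion of 22 | CC=C(O[Li])C(C)=C(O[Na])OC | intermediate (not isolated)
24 | methyl 5-hydroxy-2,4-dimethyl-3-oxo-5-(2,4,6,7,8-pentamethylbicyclo[4.2.0]octa-2,4-dien-8-yl)pentanoate (ring as in 21; side-chain diastereomers) | COC(=O)C(C)C(=O)C(C)C(O)[C@@]1(C)[C@H](C)[C@@]2(C)C=C(C)C=C(C)[C@@H]12 | intermediate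
25 | methyl 2,4-dimethyl-3,5-dioxo-5-(2,4,6,7,8-pentamethylbicyclo[4.2.0]octa-2,4-dien-8-yl)pentanoate (ring as in 21) | COC(=O)C(C)C(=O)C(C)C(=O)[C@@]1(C)[C@H](C)[C@@]2(C)C=C(C)C=C(C)[C@@H]12 | intermediate
26 | 4-hydroxy-3,5-dimethyl-6-[(1R,6R,7R,8S)-2,4,6,7,8-pentamethylbicyclo[4.2.0]octa-2,4-dien-8-yl]-2H-pyran-2-one | CC1=C(O)C(C)=C(OC1=O)[C@@]1(C)[C@H](C)[C@@]2(C)C=C(C)C=C(C)[C@@H]12 | intermediate
27 | 2-methoxy-3,5-dimethyl-6-[(1R,6R,7R,8S)-2,4,6,7,8-pentamethylbicyclo[4.2.0]octa-2,4-dien-8-yl]-4H-pyran-4-one | COc1oc([C@@]2(C)[C@H](C)[C@@]3(C)C=C(C)C=C(C)[C@@H]23)c(C)c(=O)c1C | intermediate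
28 | CNP0183511.1, 2-methoxy-3,5-dimethyl-6-(1,3,4,5,10-pentamethyl-7,8-dioxatricyclo[4.2.2.0(2,5)]dec-9-en-3-yl)-4H-pyran-4-one | COc1oc([C@@]2(C)[C@H](C)[C@@]3(C)[C@@H]4OO[C@@](C)(C=C4C)[C@@H]23)c(C)c(=O)c1C | target

**Totals and risks**

Total steps: 18. Longest linear sequence: 18 steps (1 to 28); 3 and 22 are purchased.

Steps most likely to fail:

Step 8. The ketocarbene may be intercepted (O–H insertion into methanol, 1,2-hydrogen shift from C7a) before the strained 1,2-alkyl shift takes place. The fallback reaches the same C7–C8 shift without a carbene, by the enamine–phosphoryl azide ring contraction, and sets out from 9. Condensation with pyrrolidine (TsOH cat., PhH, reflux) should give the less substituted pyrrolidine enamine F1. Diphenylphosphoryl azide (THF, rt to 60 °C) adds to it, and the triazoline loses N2 with migration of C3 to C1 to give the ring-contracted N-phosphoryl amidine F2. Hydrolysis (KOH, ethylene glycol, 120 °C; the ene-ketal is base-stable) should give the cyclobutanecarboxylic acid F3. Esterification with MeI and K2CO3 in DMF comes back to the route at 14.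

Step 5. Methyl transfer may go to the distal terminus (1,6-addition), or the hindered C3 enolate may exchange protons before it is methylated, which would give C1- or over-methylation. The fallback separates the two events and sets out from 7. Me3Al with CuBr·SMe2 (5 mol%) in THF should add 1,4, and the aluminium enolate is captured with Ac2O as the enol acetate F4. Two equivalents of MeLi at −78 °C then regenerate enolate 8 cleanly and regiospecifically, and MeI with HMPA comes back to the route at 9.

Step 9. Facial discrimination may be poor in the alkylation of the exocyclic enolate, because the convex face carries the vicinal C7 methyl. The fallback alkylates only after the diene is in place, where the cyclobutane stands pseudoaxially over the planar diene and the concave face is closed by the π-face and the in-plane C2 methyl. It sets out from 14. Hydrolysis (PPTS, wet acetone) should give the enone ester F5. KN(SiMe3)2 and PhNTf2 (the enone α′-hydrogen is more acidic than the ester α-hydrogen) give the dienyl triflate F6. Reduction (Pd(OAc)2, PPh3, HCO2H, Bu3N) gives methyl 2,4,6,7-tetramethylbicyclo[4.2.0]octa-2,4-diene-8-carboxylate F7. LiN(i-Pr)2 and MeI on F7 then come back to the route at 20, so that steps 9–12 are not needed.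

**Further compounds**

F1 | step 8 | 1-[(3R,3aR,7R,7aR)-6,6-dimethoxy-3,3a,5,7-tetramethyl-3a,6,7,7a-tetrahydro-3H-inden-2-yl]pyrrolidine (C1=C2 enamine of 9) | C1=C(N3CCCC3)[C@H](C)[C@@]2(C)C=C(C)C(OC)(OC)[C@H](C)[C@@H]12
F2 | step 8 | diphenyl N-[(3,3-dimethoxy-2,4,6,7-tetramethylbicyclo[4.2.0]oct-4-en-8-yl)(pyrrolidin-1-yl)methylidene]phosphoramidate (ring centres as in 14) | O=P(Oc1ccccc1)(Oc1ccccc1)N=C(N1CCCC1)[C@H]1[C@H](C)[C@@]2(C)C=C(C)C(OC)(OC)[C@H](C)[C@@H]12
F3 | step 8 | 3,3-dimethoxy-2,4,6,7-tetramethylbicyclo[4.2.0]oct-4-ene-8-carboxylic acid (ring centres as in 14) | OC(=O)[C@H]1[C@H](C)[C@@]2(C)C=C(C)C(OC)(OC)[C@H](C)[C@@H]12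
F4 | step 5 | 6,6-dimethoxy-3a,5,7-trimethyl-3a,6,7,7a-tetrahydro-1H-inden-2-yl acetate (cis-fused, 7-Me trans to C1) | C1C(OC(C)=O)=C[C@@]2(C)C=C(C)C(OC)(OC)[C@H](C)[C@@H]12
F5 | step 9 | methyl 2,4,6,7-tetramethyl-3-oxobicyclo[4.2.0]oct-4-ene-8-carboxylate (ring centres as in 14) | COC(=O)[C@H]1[C@H](C)[C@@]2(C)C=C(C)C(=O)[C@H](C)[C@@H]12
F6 | step 9 | methyl 2,4,6,7-tetramethyl-3-(trifluoromethanesulfonyloxy)bicyclo[4.2.0]octa-2,4-diene-8-carboxylate | COC(=O)[C@H]1[C@H](C)[C@@]2(C)C=C(C)C(OS(=O)(=O)C(F)(F)F)=C(C)[C@@H]12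
F7 | step 9 | methyl 2,4,6,7-tetramethylbicyclo[4.2.0]octa-2,4-diene-8-carboxylate (cis-fused, 6-Me and 7-Me syn) | COC(=O)[C@H]1[C@H](C)[C@@]2(C)C=C(C)C=C(C)[C@@H]12
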